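The constant to lean on is the saturation concentration of L, 57 mM in the earlier runs and in the new flasks alike, though at the start none of L is in solution. What stays open is what the plateaus mean.

the same everywhere: L 57 mM (held)
- Thursday's: Q 0.067 M; temperature 35 °C; run made earlier
- Sunday's: Q 0.15 M; temperature 70 °C; run made earlier
- south-west: Q 0.10 M; at 100 °C until 80 s, from then on at 40 °C; time 2.5 min
- south: Q 0.10 M; temperature 100 °C; time 2.5 min
- west: Q 0.10 M; temperature 70 °C; time 2.5 min
- east: Q 0.10 M; temperature 40 °C; time 2.5 min

| run | time / min | X / % |
|---|---|---|
| Thursday's | 10.0 | 11.2 |
| Thursday's | 20.0 | 19.2 |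
| Thursday's | 30.0 | 23.4 |
| Thursday's | 40.0 | 26.0 |
| Thursday's | 50.0 | 28.9 |
| Thursday's | 60.0 | 28.9 |
| Thursday's | 80.0 | 31.3 |
| Sunday's | 0.667 | 12.4 |
| Sunday's | 2.00 | 29.1 |
| Sunday's | 4.00 | 36.6 |
| Sunday's | 6.00 | 38.4 |
| Sunday's | 8.00 | 37.9 |
| Sunday's | 12.0 | 38.9 |

(scatter of a reading: 0.5 percentage points)

- the flask with the highest amount of X, in percent of the Q charged ("all alike" if they lie within 1.5 percentage points) (south-west / south / west / east / all alike)
- final X, as a percentage of the Q charged, in south-west
- final X, as a percentage of the Q charged, in south
- final X, as a percentage of the Q charged, in west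
- final X, as a percentage of the Q charged, in east

- at the start none of L is in solution

Two chemists read these runs differently. The first takes the plateaus, 31.3% at 35 °C and 38.9% at 70 °C, as equilibria that move with temperature, noting that “X does not fall afterwards”. That reading is the forecast: 44.3% in south, 43.5% in south-west, 31.8% in west, 5.1% in east, and south highest.

The second says a plateau is the end of a race. Q leaves by irreversible routes, and X is the share that one route wins. Her quantity is 0.637 at 70 °C, the branch ratio: plateau X divided by the rest of the charge, a selectivity factor. Thursday's run gives 0.456. Both are readings and carry their scatter.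

On her view the ratio ignores the charge of Q, so west, left long enough, should end near Sunday's plateau although it starts from 0.10 M and not 0.15 M. She will not stretch two ratios up to 100 °C, since another route may enter there. But Sunday's run had reached 74.8% of its plateau by 2.00 min, and south is hotter, so she expects Q gone before the cooling of south-west at 80 s. Her commitment is therefore a pair: south-west and south read the same, not 0.8 percentage points apart. That pair is the thing to watch.

The equations behind the flasks:

    Q + D → G (k = 0.0540 /M/s, Ea = 51.0 kJ/mol)
    Q → Z (k = 0.00440 /s, Ea = 96.0 kJ/mol)
    Q + D → X (k = 0.0870 /M/s, Ea = 77.0 kJ/mol)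
    L ⇌ D, rate k4*(csat - [D]) (kL = 0.200 /s)
    (constants at 70 °C)

South gives 25.5%, south-west the same 25.5%, west 31.9% and east 4.97%, so west holds most X. The forecast keeps its numbers in west and east, where Q still stood at 17% and 85%. South ends with a branch ratio of 0.342, below both earlier readings, with X over Z at 0.381, while the rate of the X route over the Z route in west is 0.97 at 0.193 min. West, left to 25.0 min, reaches 38.6%, a branch ratio of 0.629 beside Sunday's 0.637.

All runs are calculated with made-up constants; scatter was added.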